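All runs were generated by integration with made-up constants; scatter was added.

Temperature first: the zeta flask at 60 °C and the beta flask at 45 °C differ in nothing else, and the asked flask repeats zeta.

the same everywhere: substrate 0.73 M; reagent 2.19 M
- zeta: temperature 60 °C; the very flask that is asked about, followed so far
- beta: temperature 45 °C; run made earlier
- flask: temperature 60 °C; time 2.0 h

zeta run (percent of the substrate charged)

| time / min | target / % |
|---|---|
| 8.00 | 11 |
| 12.0 | 16 |
| 20.0 | 19 |
| 40.0 | 21 |
| 60.0 | 20 |
| 90.0 | 19 |

beta run (percent of the substrate charged)

| time / h | target / % |
|---|---|
| 0.250 | 3 |
| 0.417 | 8 |
| 0.667 | 10 |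
| 1.33 | 19 |
| 2.00 | 18 |
| 3.00 | 21 |

(scatter of a reading: 1.5 percentage points)

- north-east: at 2.0 h raise the temperature by 10 K, then wait 40 min
- north: change nothing and wait 40 min more
- south-west: at 2.0 h take out 90% of the target then present, then wait 40 min

- target, in percent of the substrate first charged, at 2.0 h
- the option that brings most further target ("none" if no option brings more than 2 percentage points) (north-east / north / south-west / none)
- target present, with what was taken out counted in, in percent of the substrate first charged, after north-east
- target present, with what was taken out counted in, in percent of the substrate first charged, after north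

- what is taken out of target is counted as made
- steps that have been proposed: substrate + reagent <-> target + released group; substrate <-> dormant form; target <-> isomer of the product

The proposed steps, each reversible: substrate and reagent give target and released group, substrate gives dormant form, target gives isomer of the product. In beta the last 3 readings average 19.3%, about the same as zeta's 20.0%. Call zeta's figure, a reading with its scatter, f, the plateau share: target as a fraction of substrate charged while the rate of making target over the rate of using it stands near one, so that time drops out.

Keep the books on substrate, the limiting reagent, since 0.73 M stands against 2.19 M of reagent. First entry: target, f. Second entry: substrate, dormant form and isomer of the product together, unread, 80.0%. Third entry, for south-west: 18.0% goes out as counted product, leaving a pool of 82.0%. Fourth entry: assume this pool returns to share f, so it holds 16.4% as target. The books close with a gain G = x3·f·(1−f), which is 14 percentage points, and a total of 34.4%. Zeta read 19% at 20.0 min, earlier than the 40 min on offer, so expect the refill in time. Commit to south-west, and to f for now and after north. Leave north-east open: neither run stands above 60 °C.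

The forecast gives 19.5% now, 19.5% after north, 19.5% after north-east, and picks south-west: “The level is therefore an equilibrium limit that barely depends on temperature, not a kinetic stall.” Its south-west total stands at about 29%, this reckoning's at 34.4%.

    substrate + reagent ⇌ target + released group (K = 0.880, k = 2.00 × 10⁻⁴ M⁻¹ s⁻¹, Ea = 87.0 kJ mol⁻¹, ΔH = −49.0 kJ mol⁻¹)
    substrate ⇌ dormant form (K = 0.230, k = 0.00900 s⁻¹, Ea = 93.0 kJ mol⁻¹, ΔH = −19.0 kJ mol⁻¹)
    target ⇌ isomer of the product (K = 3.00, k = 0.00120 s⁻¹, Ea = 102 kJ mol⁻¹, ΔH = −38.0 kJ mol⁻¹)
    (constants at 60 °C)

The flask gives 21.4% at 2.0 h, 21.6% after north and 26.2% after north-east, above the forecast's figure. South-west is best, bringing 15 points. At 2.00 h this flask held 58.7% as isomer of the product against 21.4% as target. G, reckoned from f, stood at 14 points for that gain.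

Take the neighbour with 1.8 M of substrate: carried over unchanged, f puts target there at 20.0%. The computed neighbour gives 17.0% at 2.00 h, 3 points lower, with 29% of its substrate still free.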